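**Retrosynthetic overview**

- Ring A is numbered C1 (aryloxy), C2 (OMe), C3 (Br), C4 (H), C5 (Br), C6 (Br); ring B is the 2-bromophenyl ring. The plan rests on one feature: the only hydrogen of ring A, at C4, lies para to the ether carbon C1 and between C3–Br and C5–Br.
- A nitrogen at C4 therefore serves three times: as NO2 it activates C1 for SNAr, as NH2 it directs both flanking bromines, and it is finally replaced by hydrogen.
- Disconnections, backwards: C4–H from C4–NH2 (hydrodediazoniation); C3–Br and C5–Br by amino-directed double bromination; C4–NH2 from C4–NO2; C1–O(ring B) by SNAr of 2-bromophenoxide on a C1 bromide para to nitro.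
- The C1 bromide comes from a Sandmeyer reaction, and C6–Br from bromination ortho to the amino group of 2-methoxy-4-nitroaniline.
- No ring is built: ring A is bought as 2-methoxy-4-nitroaniline, ring B as 2-bromophenol, and they are joined in step 3.

Key step: step 5

**Route**

Step 1
Reactants: 1 2-methoxy-4-nitroaniline; 2 N-bromosuccinimide
Product: 3 2-bromo-6-methoxy-4-nitroaniline
Conditions: NBS (1.05 equiv), MeCN, rt to 50 °C
Reagents that add atoms: N-bromosuccinimide (2), O=C1CCC(=O)N1Br
Why: Electrophilic aromatic bromination of an aniline: the amino group directs to its only free ortho carbon (para holds the nitro group), which is also meta to nitro, whereas the two carbons next to nitro are activated by methoxy alone and should not compete.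

Step 2
Reactants: 3 2-bromo-6-methoxy-4-nitroaniline
Product: 5 1,2-dibromo-3-methoxy-5-nitrobenzene, via diazonium hydrogen sulfate 4 (not isolated)
Conditions: NaNO2, conc. H2SO4/AcOH, 0–15 °C; then CuBr, 48% aq. HBr, 0 to 50 °C
Reagents that add atoms: hydrogen bromide, Br; sodium nitrite, [Na+].[O-]N=O (second nitrogen of intermediate 4 only); sulfuric acid, OS(=O)(=O)O (counter-ion of intermediate 4 only)
Why: Sandmeyer bromination: nitrosylsulfuric acid diazotises the weakly basic, doubly ortho-substituted nitroaniline and CuBr passes bromine to the aryl radical formed on loss of N2; bromide is the incoming halide so that any halide exchange at the activated carbon next to the diazonium group changes nothing.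

Step 3
Reactants: 5 1,2-dibromo-3-methoxy-5-nitrobenzene; 6 2-bromophenol
Product: 7 1-bromo-2-(2-bromophenoxy)-3-methoxy-5-nitrobenzene
Conditions: K2CO3 (2 equiv), DMSO, 100 °C, N2
Reagents that add atoms: none
Why: Nucleophilic aromatic substitution (SNAr, addition–elimination): only the bromide para to nitro can pass the charge of the Meisenheimer adduct into NO2, the neighbouring bromide being meta to nitro and the bromide of ring B unactivated, so 2-bromophenoxide should displace that one halide alone.

Step 4
Reactants: 7 1-bromo-2-(2-bromophenoxy)-3-methoxy-5-nitrobenzene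
Product: 8 3-bromo-4-(2-bromophenoxy)-5-methoxyaniline
Conditions: Fe powder, NH4Cl, EtOH/H2O (4:1), 80 °C
Reagents that add atoms: none
Why: Béchamp-type iron reduction of the nitro group by electron transfer from the metal in a nearly neutral medium, which should leave the aryl bromides and the diaryl ether untouched where catalytic hydrogenation would risk hydrodebromination.

Step 5
Reactants: 8 3-bromo-4-(2-bromophenoxy)-5-methoxyaniline; 2 N-bromosuccinimide (two equivalents)
Product: 10 2,3,6-tribromo-4-(2-bromophenoxy)-5-methoxyaniline, via monobrominated aniline 9 (not isolated)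
Conditions: NBS (2.05 equiv, in portions), MeCN, −10 °C to rt, dark; aq. Na2S2O3 quench
Reagents that add atoms: N-bromosuccinimide (2), O=C1CCC(=O)N1Br
Why: Electrophilic aromatic substitution in which NBS delivers Br+ twice to ring A through arenium ions stabilised by the amino nitrogen, first giving 9 and then 10; whichever ortho carbon reacts first, both monobromides converge on 10. The closest known reaction type is the ortho,ortho-dibromination of para-substituted anilines with NBS or Br2. No ring is closed and no stereocentre is created. The step needs ring A to react before ring B and the reaction to stop after two bromines: NH2 is the strongest donor in the molecule, its para carbon C1 is blocked by the aryloxy group, and the methoxy group (ortho to C3, para to C5) sends electron density to the same two carbons, while C6 already carries bromine so that ring A has no further free site. Ring B is activated only by an ether oxygen that it shares with the electron-poor ring A and is deactivated by its own bromine, so at low temperature with two equivalents of reagent it should stay untouched.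

Step 6
Reactants: 10 2,3,6-tribromo-4-(2-bromophenoxy)-5-methoxyaniline
Product: 12 1,2,5-tribromo-3-(2-bromophenoxy)-4-methoxybenzene, via diazonium hydrogen sulfate 11 (not isolated)
Conditions: NaNO2, conc. H2SO4/AcOH, 0–10 °C; then 50% aq. H3PO2, Cu2O (cat.), 0 °C to rt
Reagents that add atoms: sodium nitrite, [Na+].[O-]N=O (second nitrogen of intermediate 11 only); sulfuric acid, OS(=O)(=O)O (counter-ion of intermediate 11 only)
Why: Hydrodediazoniation: nitrosylsulfuric acid diazotises the weakly basic 2,6-dibromoaniline in a chloride-free medium (no halide exchange next to N2+), and H3PO2 with Cu2O reduces the diazonium ion by a radical chain in which the aryl radical takes hydrogen from a P–H bond, leaving C4–H where the nitrogen stood.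

**Compound list**

1 | 2-methoxy-4-nitroaniline | COc1cc(ccc1N)[N+](=O)[O-] | starting material
2 | N-bromosuccinimide | O=C1CCC(=O)N1Br | starting material
3 | 2-bromo-6-methoxy-4-nitroaniline | COc1cc([N+](=O)[O-])cc(Br)c1N | intermediate
4 | 2-bromo-6-methoxy-4-nitrobenzenediazonium hydrogen sulfate | COc1cc([N+](=O)[O-])cc(Br)c1[N+]#N.OS(=O)(=O)[O-] | intermediate
5 | 1,2-dibromo-3-methoxy-5-nitrobenzene | COc1cc([N+](=O)[O-])cc(Br)c1Br | intermediate
6 | 2-bromophenol | Oc1ccccc1Br | starting material
7 | 1-bromo-2-(2-bromophenoxy)-3-methoxy-5-nitrobenzene | COc1cc([N+](=O)[O-])cc(Br)c1Oc1ccccc1Br | intermediate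
8 | 3-bromo-4-(2-bromophenoxy)-5-methoxyaniline | COc1cc(N)cc(Br)c1Oc1ccccc1Br | intermediate
9 | 2,3-dibromo-4-(2-bromophenoxy)-5-methoxyaniline (first bromine para to OMe) | COc1cc(N)c(Br)c(Br)c1Oc1ccccc1Br | intermediate
10 | 2,3,6-tribromo-4-(2-bromophenoxy)-5-methoxyaniline | COc1c(Br)c(N)c(Br)c(Br)c1Oc1ccccc1Br | intermediate
11 | 2,3,6-tribromo-4-(2-bromophenoxy)-5-methoxybenzenediazonium hydrogen sulfate | COc1c(Br)c([N+]#N)c(Br)c(Br)c1Oc1ccccc1Br.OS(=O)(=O)[O-] | intermediate
12 | 1,2,5-tribromo-3-(2-bromophenoxy)-4-methoxybenzene | COc1c(Br)cc(Br)c(Br)c1Oc1ccccc1Br | target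

**Step count and risks**

Total steps: 6. Longest linear sequence: 6 steps (1 → 3 → 5 → 7 → 8 → 10 → 12).

Steps most likely to fail:

1. Step 5 (key step). The free, electron-rich amine may be oxidised or N-brominated by the N-bromo reagent and couple to coloured quinone-imine-type material before the second ring substitution is complete. The fallback masks the nitrogen as a carbamate and relies on carbamate and methoxy directing together. It sets out from 8: Boc2O in THF at 60 °C should give tert-butyl N-[3-bromo-4-(2-bromophenoxy)-5-methoxyphenyl]carbamate F3. NBS (2.2 equiv) in DMF at rt to 45 °C should then brominate the two carbons ortho to nitrogen, which are also ortho and para to OMe, to give tert-butyl N-[2,3,6-tribromo-4-(2-bromophenoxy)-5-methoxyphenyl]carbamate F4. TFA in CH2Cl2 followed by a NaHCO3 wash returns to the route at 10.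

2. Step 3. Addition of the hindered ortho-bromophenoxide to a carbon flanked by OMe and Br may be slow, and at forcing temperature O-demethylation of the methoxy group by phenoxide may intervene. The fallback reverses the polarity of the ether formation and sets out from 3. Diazotisation as in step 2 gives 4, which is hydrolysed in aqueous H2SO4 with Cu2O and Cu(NO3)2 to 2-bromo-6-methoxy-4-nitrophenol F1. Its potassium salt (tBuOK, THF, 40 °C) is O-arylated with bis(2-bromophenyl)iodonium tetrafluoroborate F2, made in one pot from 1-bromo-2-iodobenzene (mCPBA, BF3·OEt2, CH2Cl2, then 2-bromophenylboronic acid). Ligand exchange and ligand coupling at trivalent iodine should transfer the 2-bromophenyl group to oxygen without any metal, returning to the route at 7.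

3. Step 6. Diazotisation of the poorly soluble, weakly basic, doubly ortho-brominated amine may be incomplete, and in strong sulfuric acid sulfonation of ring B or capture of the diazonium ion by water may compete with reduction. The fallback is an aprotic radical deamination that sets out from 10. tert-Butyl nitrite in DMF at 60–65 °C should form 1-tert-butoxy-2-[2,3,6-tribromo-4-(2-bromophenoxy)-5-methoxyphenyl]diazene F5, which fragments with loss of N2. The aryl radical takes hydrogen from DMF, returning to the route directly at 12.

**Further compounds**

F1 | step 3 | 2-bromo-6-methoxy-4-nitrophenol | COc1cc([N+](=O)[O-])cc(Br)c1O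
F2 | step 3 | bis(2-bromophenyl)iodonium tetrafluoroborate | Brc1ccccc1[I+]c1ccccc1Br.F[B-](F)(F)F
F3 | step 5 | tert-butyl N-[3-bromo-4-(2-bromophenoxy)-5-methoxyphenyl]carbamate | COc1cc(NC(=O)OC(C)(C)C)cc(Br)c1Oc1ccccc1Br
F4 | step 5 | tert-butyl N-[2,3,6-tribromo-4-(2-bromophenoxy)-5-methoxyphenyl]carbamate | COc1c(Br)c(NC(=O)OC(C)(C)C)c(Br)c(Br)c1Oc1ccccc1Br
F5 | step 6 | 1-tert-butoxy-2-[2,3,6-tribromo-4-(2-bromophenoxy)-5-methoxyphenyl]diazene | COc1c(Br)c(N=NOC(C)(C)C)c(Br)c(Br)c1Oc1ccccc1Br
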